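The readings come from a simulation for an exercise; the scatter is artificial.

Count every amount as a share of the charge, whether already fed or not. Once the feed has ended at 6.0 h, what has passed beyond first product is the charge minus substrate minus first product.

| setting | epsilon | alpha | flask |
|---|---|---|---|
| substrate | 0.048 M (fed, over 6.0 h) | 0.072 M (fed, over 6.0 h) | 0.096 M (fed, over 6.0 h) |
| gas | 4 mM (held) | 4 mM (held) | 4.0 mM (held) |
| remark | run made earlier | run made earlier |  |
| time |  |  | 30 h |

- epsilon (time / h: first product / %, substrate / %): 2.50: 7, 14; 5.00: 10, 25; 10.0: 2, 2; 15.0: 0, 0; 30.0: 1, 0
- alpha (time / h: first product / %, substrate / %): 2.50: 10, 23; 5.00: 18, 37; 10.0: 29, 14; 15.0: 5, 2; 30.0: 2, 0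

(standard deviation of a reading: 2 percentage points)

- the numbers in the tables scatter with a standard deviation of 2 percentage points
- at the start none of the gas is in solution
- a reading or a percentage of first product counts all its forms, free or not
- percentages count the whole charge, also what has not yet gone in

1. time, not beyond 30 h, at which the flask holds most first product
2. the amount of first product, in percent of the substrate charged, at that time

Read that share in the alpha run at 10.0 h: 57.0%. At a steady pace, alpha would need 17.5 h to pass its charge on. The epsilon run, read at 10.0 h, gives 10.4 h. These times stand in the ratio 1.68, and the charges in the ratio 1.50. So take the pace as zero-order, the same at either charge, and scale alpha to the flask: 23.4 h. Call this the clearing time: the charge divided by the steady pace at which it passes beyond first product. In this reckoning, the share passed on at a given time is that time divided by the clearing time.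

Now run the flask slowly. At the start none of the gas is in solution. During its feed, alpha reads 23% substrate at 2.50 h and 37% at 5.00 h, more. Late on, alpha reads 2% substrate at 15.0 h, so let first product fall along one minus the passed share. In my reckoning for the flask, that line ends at the clearing time, inside the longest time allowed. Join the ends in the middle. Alpha's highest reading of first product stands at 10.0 h. Borrow that time and alpha's 14% substrate for the flask. My reckoning gives the flask 43.3% first product at that time.

The forecast says 33% at 10.5 h, less than mine, holding that “the second step is saturated”.

The flask gives 45.2% at 10.9 h.

    substrate + coupling partner → first product (k = 1500 /M/h)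
    coupling partner + bis adduct → triple product (k = 1000 /M/h)
    crystals ⇌ first product, rate k3*(cs3 - [first product]) while solid is left; crystals form when [first product] > cs3 (solubility = 5.90 mM, k = 11.0 /h)
    gas ⇌ coupling partner, rate k4*(csat - [coupling partner]) (kL = 3.60 /h)
    coupling partner + first product → bis adduct (k = 3200 /M/h)

At that time the clearing time puts 46.6% beyond first product, and the flask holds 41.7% as bis adduct and triple product. Now take the neighbour with 0.24 M substrate. Its reckoned clearing time is 58.5 h, longer than the time allowed. So at 30.0 h the reckoned passed share is 51.3%. That neighbour holds 39.6% as bis adduct and triple product, and 60.3% first product.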